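A percent of the substrate charge is the unit of this ledger, and a rate in it is such a share per hour.

all flasks: gas 150 mM (held); initiator 10 mM
- zeta: substrate 1 M; scavenger 0.10 M; run made earlier
- eta: substrate 1 M; scavenger 0.46 M; run made earlier
- theta: substrate 1 M; scavenger 2.3 M; run made earlier
- summer: substrate 1.0 M; scavenger 0.120 M; time 2.0 d
- noon: substrate 1.0 M; scavenger 0.250 M; time 2.0 d
- dawn: substrate 1.0 M; scavenger 0.500 M; time 2.0 d
- dusk: substrate 1.0 M; scavenger 1.00 M; time 2.0 d
- winter: substrate 1.0 M; scavenger 2.00 M; time 2.0 d

| run | time / h | product / % | substrate / % |
|---|---|---|---|
| zeta | 2.00 | 5 | 94 |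
| zeta | 6.00 | 6 | 89 |
| zeta | 12.0 | 14 | 79 |
| zeta | 15.0 | 13 | 70 |
| zeta | 25.0 | 26 | 53 |
| eta | 5.00 | 2 | 92 |
| eta | 10.0 | 9 | 87 |
| eta | 15.0 | 17 | 80 |
| eta | 20.0 | 24 | 68 |
| eta | 25.0 | 25 | 65 |
| theta | 2.00 | 3 | 97 |
| theta | 6.00 | 6 | 91 |
| theta | 12.0 | 16 | 83 |
| theta | 15.0 | 19 | 79 |
| theta | 25.0 | 25 | 68 |

(standard deviation of a reading: 2 percentage points)

- the earlier runs were read with a standard deviation of 2 percentage points
- at the start none of the gas is in solution
- "hardly changes" means that all values lie within two and a half points (for a concentration: within two and a half percent of the largest)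
- a reading of substrate is of its free form alone

- amount of product at the end, in percent of the substrate charged for summer, noon, dawn, dusk, winter, in this order
- how that number moves from the first to the last of them (hardly changes / rises all the way / falls, then rises / falls all the way / rises, then falls)

Saturated, the gas amounts to 15.0 % of the substrate charge, less than the substrate itself, and none of it is in solution at the start. Yet zeta holds 26 % of product after 25.0 h, more than one saturated solution could supply if each product takes up one gas, as this reckoning assumes. The gas must therefore enter during the run, and the ledger of this limiting reagent has entries for gas that has entered, gas standing dissolved and gas leaving as product. The dissolved entry is taken as small, since the readings show no lag beyond their scatter of 2 percentage points.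

The product entry hardly differs between runs: after 25.0 h it reads 26 %, 25 % and 25 %, while scavenger spans 0.10 M to 2.3 M and substrate reads 53 % to 68 %. Pooling the last two readings of each run gives

feed = 132 % / 125 h = 0.0106 h⁻¹

This is the feed, the fraction of the substrate charge entering as gas and leaving as product per hour. The books for each asked flask then close at

product = feed × 2.0 d = 50.7 %, give or take 1.9 points

The entry holds while substrate lasts. Zeta, with less scavenger than summer, lost free substrate over its 25.0 h at a pace that, carried forward as an estimate, comes to 90.2 % of the charge in 2.0 d, less than the whole. The row should therefore stay flat.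

The forecast instead ran from 36.6 % to 42.2 %, rises all the way, holding that “More scavenger spares substrate, so product rises”.

The flasks give 51.8 % at 0.120 M and 51.8 % at 2.00 M, and the row hardly changes, 1.1 points above the reckoned figure. Summer ended with partner at 1.34 × 10⁻⁶ M, its making and using standing at a ratio of 1.00.

    initiator → 2 initiating radical (k = 3.30 × 10⁻⁶ min⁻¹)
    substrate + initiating radical → capped initiator + first chain carrier (k = 25000 M⁻¹ s⁻¹)
    partner + first chain carrier → product + second chain carrier (k = 15000 M⁻¹ s⁻¹)
    substrate + second chain carrier → released group + first chain carrier (k = 3.20 × 10⁵ M⁻¹ min⁻¹)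
    2 second chain carrier → ended chains (k = 7.50 × 10⁷ M⁻¹ s⁻¹)
    gas ⇌ partner, rate k6*(csat - [partner]) (kL = 0.00120 min⁻¹)
    substrate + released group ⇌ idle adduct, settled at all times (K = 7.40 M⁻¹)
    scavenger + released group → scavenged by-product (k = 0.0260 M⁻¹ min⁻¹)

Carried on to 20.0 d, the feed reckons 509 % of the charge for summer, more than the 99.0 % of product standing then beside 0.139 % of substrate.

The earlier runs and the new flask are simulated for substances that don't exist; noise was put on by code.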